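## The problem

The target 25 is a (3R)-3-hydroxyisoflavanone. A chroman-4-one (ring C) is fused to a phloroglucinol-type ring A carrying hydroxyls at C5 and C7 and a prenyl group at C6. Ring B (2'-methoxy, 3'-prenyl, 4'-hydroxy) is attached at C3. C3 is the only stereocentre, a fully substituted carbinol bonded to O, C2, C4 and C1', so no other centre can guide it and a catalyst or reagent has to set it. Once set it cannot epimerise by enolisation, but it can be lost by retro-aldol cleavage of C2–C3 or by an α-ketol shift. Ring A hides a regiochemical trap: the oxygens on C5 and C8a both flank the C4 carbonyl and differ only in that C5–O has the prenyl group as neighbour, so closing ring C through the wrong oxygen gives the 8-prenyl isomer. Ring B is a contiguously tetrasubstituted benzene with the prenyl group between two oxygens. Both prenyl groups sit ortho to phenols and will not survive strong protic or Lewis acids (chroman formation), hydrogenation, electrophilic oxidants or halogenating agents, and the β-hydroxy/β-aryloxy ketone does not tolerate strong base. The enabling feature is that C3 is the α-carbon of a deoxybenzoin, flanked by ring B and the C4 carbonyl, and bears exactly one hydroxyl and one carbon (C2) at the oxidation level of formaldehyde, so a carbene at C3 can collect water and formaldehyde in a single operation.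

## Retrosynthesis

**25 from 24.** Only the three aryl acetal C–O bonds are cut. The 5-, 7- and 4'-hydroxyls are carried as methoxymethyl ethers because these survive organolithium and Grignard reagents, a rhodium carbene and fluoride, and come off with dilute acid mild enough to leave the prenyl groups alone. The forward step must hydrolyse three acetals without adding the freed phenols to the neighbouring double bonds.

**24 from 23 from 22.** The O1–C2 bond of ring C is cut, giving the open-chain phenol diol 23, whose O1 is masked in 22 as a triisopropylsilyl ether. Closing ring C at this ether bond, rather than at C3–C4 or O1–C8a, means the stereocentre is already in place and is not touched (substitution occurs at C2), and the only nucleophile asked to react is an acidic, ketone-flanked phenol. The silyl group on O1 is the one protecting group that differs from the others, which settles the C5–O versus O1 question. The forward reactions are a buffered desilylation and an intramolecular Mitsunobu etherification.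

**22 from 18, 19 and 20.** The C3–O and C2–C3 bonds are cut together, leading to diazo ketone 18, formaldehyde 19 and water 20. This cut removes the stereocentre, the tertiary hydroxyl and the one-carbon unit in one stroke and leaves a diazo derivative of a deoxybenzoin, the classical isoflavonoid intermediate. Against stepwise α-hydroxymethylation and α-hydroxylation it saves two or three operations and avoids strongly basic enolate chemistry on an open-chain β-hydroxy ketone. The forward reaction must generate a carbene at C3 with a dirhodium carboxylate, let water add to it, and intercept the resulting ylide or enol with formaldehyde under a chiral phosphoric acid before proton transfer. Formaldehyde is used as anhydrous monomer in large excess and water is held to about two equivalents, because both water and the acid shuttle protons and methanol would compete as the O–H component.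

**18 from 17 from 16 from 7 and 14.** The diazo group is traced to the activated methylene of deoxybenzoin 17, and 17 to the secondary alcohol 16. The C3–C4 bond (isoflavanone numbering) is then cut between ring A aldehyde 7 and benzylmagnesium chloride 15, made from benzyl chloride 14. This divides the molecule into two arenes of similar size. A Friedel–Crafts or Hoesch acylation of a ring A phenol would be shorter but cannot tell the two ortho oxygens apart. The forward steps are a Grignard addition at low temperature, a neutral oxidation and a Regitz diazo transfer.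

**7 from 6 from 4 from 2 from 1.** In ring A the C6–prenyl bond and the O1–Si bond are cut. Aldehyde 1 is symmetric, and bis-acetalisation leaves one chelated hydroxyl free in 2. Prenylating that oxygen with 3 gives 4, and a para-Claisen rearrangement moves the prenyl group to the carbon para to it, the position between the two acetal oxygens. The same event frees exactly the oxygen that will become O1, so phenol 6 has the correct substitution pattern without any regiochemical choice. Silylation gives 7. Direct C-prenylation of 1 or 2 would give mixtures and could not differentiate the ortho oxygens.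

**14 from 12 from 10 from 9 from 8.** In ring B the C3'–prenyl bond is cut last. Commercial aldehyde 8 already holds the carbon that becomes C3 of the target para to the hydroxyl and ortho to the methoxyl. After acetal protection (9) and reduction (10), the only ring position flanked by two ether oxygens is the one that must carry the prenyl group, so directed lithiation and allylation with 3 give 12, and the alcohol is exchanged for chloride in 14. Electrophilic substitution on a simpler resorcinol ether would not distinguish the positions para to the two oxygens.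

## Roads not taken

**Alternative 1:** Here the C3–O bond is formed on the isoflavone A1 by nucleophilic (Weitz–Scheffer) epoxidation with tert-butyl hydroperoxide and KOH under a chiral cinchona ammonium salt, giving the cis-fused 2,3-epoxyisoflavanone A2. The extra C2–O bond would then have to be cleaved reductively.
- Merits: A1 is two operations from deoxybenzoin 17 (fluoride, then condensation with a formamide acetal). Hydroperoxide anion leaves the electron-rich prenyl alkenes alone. Asymmetric nucleophilic epoxidation of enones under phase transfer is an established reaction class, so the stereo-defining step has closer precedent than the one chosen here.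
- Weak points: the enone of A1 is a vinylogous ester, deactivated further by the 5,7-dioxygenation and shielded by the twisted 2'-methoxyaryl group. A2 is an acetal-type oxirane that hydroxide or alcohols open at C2 under the conditions that form it. The follow-up is the harder problem: a hydride must cleave the oxirane C2–O bond while sparing the ring C2–O1 bond, the C4 ketone and the acetals.
- Comparison: this road wins on precedent for setting C3, but it installs and then removes an oxygen and moves the risk to a reduction with no close model. The chosen plan forms C3 with C2 already at its final oxidation level.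

**Alternative 2:** The ring A aryl glyoxylate A3, bound to a chiral Sc(OTf)3–ligand complex, would be irradiated so that the excited ketone abstracts hydrogen from the ortho OCH3 group and the biradical closes to the 3-hydroxy-2,3-dihydrobenzofuran ester A4 (Norrish–Yang cyclisation). Addition of a ring B aryl metal to the ester would give ketone A5, and an α-ketol shift of the CH2 group would expand the ring to the isoflavanone.
- Merits: O1–C2 comes from a plain methyl ether, no diazo compound is needed, and the tertiary carbinol is made without enolate chemistry.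
- Weak points: triplet ketones react with trisubstituted alkenes (oxetane formation, allylic hydrogen abstraction), so the prenyl group is at risk. Enantiocontrol of this photocyclisation by a chiral Lewis acid has little precedent. Arylation of A4 must stop at ketone A5 beside a free tertiary alcohol. The ketol shift is reversible, must move CH2 rather than the aryl carbon and must transfer chirality cleanly.
- Comparison: three steps of low precedent stand against one in the chosen plan, and the sequence is longer. It has no advantage in protecting-group economy, since the O1 methyl and the C5 silyl ether must still be differentiated.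

**Alternative 3:** The C3–C4 bond is cut. Keto-aldehyde A6, the ether of phenol 6 with the ring B α-bromo ketone A8, would be treated with a chiral triazolylidene. The Breslow intermediate of the ring A aldehyde adds to the aryl ketone, closing ring C and giving the protected (3R)-3-hydroxyisoflavanone A7, which is identical with 24.
- Merits: intramolecular aldehyde–ketone benzoin reactions of salicylaldehyde-derived phenacyl ethers are an established asymmetric route to 3-hydroxychroman-4-ones. The ring and the stereocentre form together, and no diazo chemistry, Grignard coupling, oxidation, desilylation or Mitsunobu step is needed. On precedent and step count this road is better than the chosen one.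
- Weak points for this target: the aldehyde of A6 is flanked by two ortho oxygens and is strongly electron-rich, which slows Breslow intermediate formation. The base needed to generate the carbene can enolise the phenacyl ketone, which then condenses with the aldehyde to a 2-aroylbenzofuran. A8 requires α-halogenation of a ketone in the presence of a prenyl group and an activated arene.
- Comparison: the chosen plan sets against it fragments that are joined without α-halo ketones, a key step run under nearly neutral conditions on an open-chain substrate where hindrance at the ring A carbonyl helps rather than hinders, and the fact that failure of the key step still leaves deoxybenzoin 17, from which a known-chemistry detour reaches 24.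

Key step: step 12

Assumption: the enantiomer of the phosphoric acid that delivers the 2R diol 22 can be identified in a first screen, and the route is written for it.

## Route

Step 1
Reactants: 1 2,4,6-trihydroxybenzaldehyde
Product: 2 2-hydroxy-4,6-bis(methoxymethoxy)benzaldehyde
Conditions: MOMCl (2.2 equiv), i-Pr2NEt, CH2Cl2, 0 °C
Reagents that add atoms: chloromethyl methyl ether, COCCl
Why: Williamson-type O-alkylation; the para hydroxyl and one of the two equivalent ortho hydroxyls react, and the remaining ortho hydroxyl is held in a hydrogen bond to the formyl oxygen and should stay free.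

Step 2
Reactants: 2 2-hydroxy-4,6-bis(methoxymethoxy)benzaldehyde; 3 prenyl bromide (1-bromo-3-methylbut-2-ene)
Product: 4 2,4-bis(methoxymethoxy)-6-[(3-methylbut-2-en-1-yl)oxy]benzaldehyde
Conditions: K2CO3, DMF, rt
Reagents that add atoms: none
Why: Williamson etherification of the phenoxide at the primary allylic carbon; O-alkylation is favoured in a dipolar aprotic solvent.

Step 3
Reactants: 4 2,4-bis(methoxymethoxy)-6-[(3-methylbut-2-en-1-yl)oxy]benzaldehyde
Product: 6 6-hydroxy-2,4-bis(methoxymethoxy)-3-(3-methylbut-2-en-1-yl)benzaldehyde, via ortho-dienone 5 (not isolated)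
Conditions: PhNEt2, 195 °C, sealed tube, argon
Reagents that add atoms: none
Why: para-Claisen rearrangement: the aromatic Claisen shift to the open ortho carbon gives dienone 5, whose crowded tertiary allyl group is passed on by a Cope shift to the para carbon between the two acetal oxygens before enolisation, and the double [3,3] shift restores the linear prenyl group; the same sequence is known for the corresponding acetophenone.

Step 4
Reactants: 6 6-hydroxy-2,4-bis(methoxymethoxy)-3-(3-methylbut-2-en-1-yl)benzaldehyde
Product: 7 2,4-bis(methoxymethoxy)-3-(3-methylbut-2-en-1-yl)-6-(triisopropylsilyloxy)benzaldehyde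
Conditions: TIPSCl, imidazole, DMAP (cat.), DMF, rt to 40 °C
Reagents that add atoms: chlorotriisopropylsilane, CC(C)[Si](Cl)(C(C)C)C(C)C
Why: Silylation of a phenol; the bulky silyl group is chosen because it resists migration to a neighbouring alkoxide, survives DBU, and makes the future O1 a poor donor toward the carbene of step 12.

Step 5
Reactants: 8 4-hydroxy-2-methoxybenzaldehyde
Product: 9 2-methoxy-4-(methoxymethoxy)benzaldehyde
Conditions: MOMCl, i-Pr2NEt, CH2Cl2, 0 °C to rt
Reagents that add atoms: chloromethyl methyl ether, COCCl
Why: O-alkylation of the only phenol; the acetal ether later serves as the stronger of two cooperating directing groups.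

Step 6
Reactants: 9 2-methoxy-4-(methoxymethoxy)benzaldehyde
Product: 10 [2-methoxy-4-(methoxymethoxy)phenyl]methanol
Conditions: NaBH4, MeOH, 0 °C
Reagents that add atoms: none
Why: Borohydride reduction of an aromatic aldehyde; this removes the electrophilic carbonyl before the organolithium step and supplies the benzylic oxygen to be exchanged for chloride.

Step 7
Reactants: 10 [2-methoxy-4-(methoxymethoxy)phenyl]methanol; 3 prenyl bromide (1-bromo-3-methylbut-2-ene)
Product: 12 [2-methoxy-4-(methoxymethoxy)-3-(3-methylbut-2-en-1-yl)phenyl]methanol, via dilithio species 11 (not isolated)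
Conditions: n-BuLi (2.2 equiv), THF, 0 °C; then CuBr·SMe2 (10 mol %), 3, −78 to 0 °C; H2O
Reagents that add atoms: none
Why: Directed ortho-metalation: the first equivalent of base forms the alkoxide and the second removes the ring proton flanked by the methoxy and methoxymethoxy oxygens, the only doubly activated site; copper-catalysed allylic substitution at the primary carbon of 3 then gives the linear prenyl group.

Step 8
Reactants: 12 [2-methoxy-4-(methoxymethoxy)-3-(3-methylbut-2-en-1-yl)phenyl]methanol
Product: 14 1-(chloromethyl)-2-methoxy-4-(methoxymethoxy)-3-(3-methylbut-2-en-1-yl)benzene, via benzyl mesylate 13 (not isolated)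
Conditions: MsCl, LiCl, 2,4,6-collidine, DMF, 0 °C; used crude
Reagents that add atoms: lithium chloride, [Li+].[Cl-] (source of the chloride in 14; methanesulfonyl chloride, CS(=O)(=O)Cl, only activates the hydroxyl as mesylate 13)
Why: Mesylation and in situ chloride displacement under buffered conditions (Collington–Meyers type), which spare the acetal and the alkene; the electron-rich benzylic chloride is not stored.

Step 9
Reactants: 14 1-(chloromethyl)-2-methoxy-4-(methoxymethoxy)-3-(3-methylbut-2-en-1-yl)benzene; 7 2,4-bis(methoxymethoxy)-3-(3-methylbut-2-en-1-yl)-6-(triisopropylsilyloxy)benzaldehyde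
Product: 16 rac-1-[2,4-bis(methoxymethoxy)-3-(3-methylbut-2-en-1-yl)-6-(triisopropylsilyloxy)phenyl]-2-[2-methoxy-4-(methoxymethoxy)-3-(3-methylbut-2-en-1-yl)phenyl]ethan-1-ol, via benzylmagnesium chloride 15 (not isolated)
Conditions: 14 (1.5 equiv), Mg turnings, THF, 0 °C, slow addition; then 7, THF, −78 °C; aq NH4Cl at −78 °C
Reagents that add atoms: none
Why: Grignard addition of a benzylmagnesium chloride to an aromatic aldehyde; slow formation of 15 over excess magnesium limits Wurtz coupling, and addition and quench at −78 °C keep the silyl group on the phenol oxygen; the new carbinol centre is racemic and is removed in step 10.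

Step 10
Reactants: 16 rac-1-[2,4-bis(methoxymethoxy)-3-(3-methylbut-2-en-1-yl)-6-(triisopropylsilyloxy)phenyl]-2-[2-methoxy-4-(methoxymethoxy)-3-(3-methylbut-2-en-1-yl)phenyl]ethan-1-ol
Product: 17 1-[2,4-bis(methoxymethoxy)-3-(3-methylbut-2-en-1-yl)-6-(triisopropylsilyloxy)phenyl]-2-[2-methoxy-4-(methoxymethoxy)-3-(3-methylbut-2-en-1-yl)phenyl]ethan-1-one
Conditions: Dess–Martin periodinane, NaHCO3, CH2Cl2, 0 °C to rt
Reagents that add atoms: none
Why: Dess–Martin oxidation of a secondary benzylic alcohol under buffered, neutral conditions that leave electron-rich arenes, trisubstituted alkenes, acetals and the silyl ether untouched.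

Step 11
Reactants: 17 1-[2,4-bis(methoxymethoxy)-3-(3-methylbut-2-en-1-yl)-6-(triisopropylsilyloxy)phenyl]-2-[2-methoxy-4-(methoxymethoxy)-3-(3-methylbut-2-en-1-yl)phenyl]ethan-1-one
Product: 18 1-[2,4-bis(methoxymethoxy)-3-(3-methylbut-2-en-1-yl)-6-(triisopropylsilyloxy)phenyl]-2-diazo-2-[2-methoxy-4-(methoxymethoxy)-3-(3-methylbut-2-en-1-yl)phenyl]ethan-1-one
Conditions: 4-acetamidobenzenesulfonyl azide, DBU, MeCN (dry), 0 °C to rt
Reagents that add atoms: 4-acetamidobenzenesulfonyl azide, CC(=O)Nc1ccc(cc1)S(=O)(=O)N=[N+]=[N-]
Why: Regitz diazo transfer to the methylene of a deoxybenzoin, which is acidic enough (aryl and aroyl activation) for direct transfer with an amidine base; dry conditions protect the aryl silyl ether.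

Step 12
Reactants: 18 1-[2,4-bis(methoxymethoxy)-3-(3-methylbut-2-en-1-yl)-6-(triisopropylsilyloxy)phenyl]-2-diazo-2-[2-methoxy-4-(methoxymethoxy)-3-(3-methylbut-2-en-1-yl)phenyl]ethan-1-one; 19 formaldehyde; 20 water
Product: 22 (2R)-1-[2,4-bis(methoxymethoxy)-3-(3-methylbut-2-en-1-yl)-6-(triisopropylsilyloxy)phenyl]-2,3-dihydroxy-2-[2-methoxy-4-(methoxymethoxy)-3-(3-methylbut-2-en-1-yl)phenyl]propan-1-one, via enediol 21 (not isolated)
Conditions: Rh2(OAc)4 (2 mol %), 3,3'-bis(2,4,6-triisopropylphenyl)-1,1'-binaphthyl-2,2'-diyl hydrogen phosphate (TRIP, 10 mol %, using the enantiomer that gives the 2R diol), 19 (anhydrous monomer from cracked paraformaldehyde, in THF, 10 equiv), 20 (2 equiv), CH2Cl2, 0 °C, slow addition of 18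
Reagents that add atoms: none
Why: Proposed new method: Rh2(OAc)4 should turn 18 into a rhodium carbene at the future C3, water adds to give an oxonium ylide that tautomerises to enediol 21, and 21 is hydroxymethylated at the former carbene carbon by formaldehyde before the 1,2-hydrogen shift that would give the plain benzoin; the closest known reaction type is the three-component coupling of aryldiazoacetates with water or alcohols and activated aldehydes or imines under Rh2(OAc)4 and a chiral phosphoric acid. No ring is closed; the step forms the C3–O and C2–C3 bonds. The C3 stereocentre is set by the phosphoric acid, which is expected to hold the enol hydroxyl at its phosphoryl oxygen and formaldehyde at its acidic proton so that the electrophile reaches one face of the enol only. Three selectivities are needed: water must beat the ortho ether oxygens of ring A, the prenyl alkenes and the OCH3 C–H bonds as carbene trap; aldol capture must beat proton transfer; and the C–C bond must form at the ring B carbon of 21, not the ring A carbon. The bulky silyl ether on O1, the twist of the 2,6-disubstituted ring A out of the carbonyl plane, the large excess of monomeric formaldehyde, the small amount of water and the slow addition of 18 are relied on for the first two, and the crowding around the ring A carbon for the third. Methanol-free formaldehyde is essential, since methanol would enter as the O–H component and give the C3 methyl ether.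

Step 13
Reactants: 22 (2R)-1-[2,4-bis(methoxymethoxy)-3-(3-methylbut-2-en-1-yl)-6-(triisopropylsilyloxy)phenyl]-2,3-dihydroxy-2-[2-methoxy-4-(methoxymethoxy)-3-(3-methylbut-2-en-1-yl)phenyl]propan-1-one
Product: 23 (2R)-2,3-dihydroxy-1-[6-hydroxy-2,4-bis(methoxymethoxy)-3-(3-methylbut-2-en-1-yl)phenyl]-2-[2-methoxy-4-(methoxymethoxy)-3-(3-methylbut-2-en-1-yl)phenyl]propan-1-one
Conditions: Bu4NF, AcOH (1:1), THF, 0 °C
Reagents that add atoms: none
Why: Fluoride cleavage of an aryl silyl ether; acetic acid buffers the phenoxide so that the β-hydroxy ketone should not lose formaldehyde by retro-aldol reaction, and the acetal ethers are inert to fluoride.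

Step 14
Reactants: 23 (2R)-2,3-dihydroxy-1-[6-hydroxy-2,4-bis(methoxymethoxy)-3-(3-methylbut-2-en-1-yl)phenyl]-2-[2-methoxy-4-(methoxymethoxy)-3-(3-methylbut-2-en-1-yl)phenyl]propan-1-one
Product: 24 (3R)-3-hydroxy-3-[2-methoxy-4-(methoxymethoxy)-3-(3-methylbut-2-en-1-yl)phenyl]-5,7-bis(methoxymethoxy)-6-(3-methylbut-2-en-1-yl)-2,3-dihydro-4H-chromen-4-one
Conditions: PPh3, DIAD, THF, 0 °C to rt
Reagents that add atoms: none
Why: Intramolecular Mitsunobu etherification (6-exo-tet): the ketone-flanked phenol is the only acidic pronucleophile and the primary hydroxyl the only one readily activated, so O1–C2 forms without touching C3, whose configuration is retained; if the tertiary hydroxyl first closes to the oxirane, attack of the phenol at its CH2 leads to the same product.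

Step 15
Reactants: 24 (3R)-3-hydroxy-3-[2-methoxy-4-(methoxymethoxy)-3-(3-methylbut-2-en-1-yl)phenyl]-5,7-bis(methoxymethoxy)-6-(3-methylbut-2-en-1-yl)-2,3-dihydro-4H-chromen-4-one
Product: 25 (3R)-3,5,7-trihydroxy-3-[4-hydroxy-2-methoxy-3-(3-methylbut-2-en-1-yl)phenyl]-6-(3-methylbut-2-en-1-yl)-2,3-dihydro-4H-chromen-4-one (CNP0157505.1)
Conditions: aq HCl (3 M), MeOH, 40 °C
Reagents that add atoms: none
Why: Acid-catalysed acetal exchange of three aryl methoxymethyl ethers with methanol; under dilute acid at mild temperature this should be faster than addition of the freed phenols to the prenyl double bonds, and C3, which bears no hydrogen, is not affected.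

## Compound list

1 | 2,4,6-trihydroxybenzaldehyde | O=Cc1c(O)cc(O)cc1O | starting material
2 | 2-hydroxy-4,6-bis(methoxymethoxy)benzaldehyde | O=Cc1c(O)cc(OCOC)cc1OCOC | intermediate
3 | prenyl bromide (1-bromo-3-methylbut-2-ene) | CC(C)=CCBr | starting material
4 | 2,4-bis(methoxymethoxy)-6-[(3-methylbut-2-en-1-yl)oxy]benzaldehyde | O=Cc1c(OCC=C(C)C)cc(OCOC)cc1OCOC | intermediate
5 | ortho-dienone: rac-2,4-bis(methoxymethoxy)-5-(2-methylbut-3-en-2-yl)-6-oxocyclohexa-1,3-diene-1-carbaldehyde | O=CC1=C(OCOC)C=C(OCOC)C(C(C)(C)C=C)C1=O | intermediate
6 | 6-hydroxy-2,4-bis(methoxymethoxy)-3-(3-methylbut-2-en-1-yl)benzaldehyde | O=Cc1c(O)cc(OCOC)c(CC=C(C)C)c1OCOC | intermediate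
7 | 2,4-bis(methoxymethoxy)-3-(3-methylbut-2-en-1-yl)-6-(triisopropylsilyloxy)benzaldehyde | O=Cc1c(O[Si](C(C)C)(C(C)C)C(C)C)cc(OCOC)c(CC=C(C)C)c1OCOC | intermediate
8 | 4-hydroxy-2-methoxybenzaldehyde | COc1cc(O)ccc1C=O | starting material
9 | 2-methoxy-4-(methoxymethoxy)benzaldehyde | COCOc1ccc(C=O)c(OC)c1 | intermediate
10 | [2-methoxy-4-(methoxymethoxy)phenyl]methanol | COCOc1ccc(CO)c(OC)c1 | intermediate
11 | dilithio species: lithium [3-lithio-2-methoxy-4-(methoxymethoxy)phenyl]methanolate | [Li]OCc1ccc(OCOC)c([Li])c1OC | intermediate
12 | [2-methoxy-4-(methoxymethoxy)-3-(3-methylbut-2-en-1-yl)phenyl]methanol | COCOc1ccc(CO)c(OC)c1CC=C(C)C | intermediate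
13 | benzyl mesylate: [2-methoxy-4-(methoxymethoxy)-3-(3-methylbut-2-en-1-yl)phenyl]methyl methanesulfonate | COCOc1ccc(COS(C)(=O)=O)c(OC)c1CC=C(C)C | intermediate
14 | 1-(chloromethyl)-2-methoxy-4-(methoxymethoxy)-3-(3-methylbut-2-en-1-yl)benzene | COCOc1ccc(CCl)c(OC)c1CC=C(C)C | intermediate
15 | [2-methoxy-4-(methoxymethoxy)-3-(3-methylbut-2-en-1-yl)benzyl]magnesium chloride | COCOc1ccc(C[Mg]Cl)c(OC)c1CC=C(C)C | intermediate
16 | rac-1-[2,4-bis(methoxymethoxy)-3-(3-methylbut-2-en-1-yl)-6-(triisopropylsilyloxy)phenyl]-2-[2-methoxy-4-(methoxymethoxy)-3-(3-methylbut-2-en-1-yl)phenyl]ethan-1-ol | COCOc1ccc(CC(O)c2c(O[Si](C(C)C)(C(C)C)C(C)C)cc(OCOC)c(CC=C(C)C)c2OCOC)c(OC)c1CC=C(C)C | intermediate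
17 | 1-[2,4-bis(methoxymethoxy)-3-(3-methylbut-2-en-1-yl)-6-(triisopropylsilyloxy)phenyl]-2-[2-methoxy-4-(methoxymethoxy)-3-(3-methylbut-2-en-1-yl)phenyl]ethan-1-one | COCOc1ccc(CC(=O)c2c(O[Si](C(C)C)(C(C)C)C(C)C)cc(OCOC)c(CC=C(C)C)c2OCOC)c(OC)c1CC=C(C)C | intermediate
18 | 1-[2,4-bis(methoxymethoxy)-3-(3-methylbut-2-en-1-yl)-6-(triisopropylsilyloxy)phenyl]-2-diazo-2-[2-methoxy-4-(methoxymethoxy)-3-(3-methylbut-2-en-1-yl)phenyl]ethan-1-one | COCOc1ccc(C(=[N+]=[N-])C(=O)c2c(O[Si](C(C)C)(C(C)C)C(C)C)cc(OCOC)c(CC=C(C)C)c2OCOC)c(OC)c1CC=C(C)C | intermediate
19 | formaldehyde | C=O | starting material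
20 | water | O | starting material
21 | enediol: 1-[2,4-bis(methoxymethoxy)-3-(3-methylbut-2-en-1-yl)-6-(triisopropylsilyloxy)phenyl]-2-[2-methoxy-4-(methoxymethoxy)-3-(3-methylbut-2-en-1-yl)phenyl]ethene-1,2-diol (geometry not defined) | COCOc1ccc(C(O)=C(O)c2c(O[Si](C(C)C)(C(C)C)C(C)C)cc(OCOC)c(CC=C(C)C)c2OCOC)c(OC)c1CC=C(C)C | intermediate
22 | (2R)-1-[2,4-bis(methoxymethoxy)-3-(3-methylbut-2-en-1-yl)-6-(triisopropylsilyloxy)phenyl]-2,3-dihydroxy-2-[2-methoxy-4-(methoxymethoxy)-3-(3-methylbut-2-en-1-yl)phenyl]propan-1-one | COc1c([C@@](O)(CO)C(=O)c2c(O[Si](C(C)C)(C(C)C)C(C)C)cc(OCOC)c(CC=C(C)C)c2OCOC)ccc(OCOC)c1CC=C(C)C | intermediate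
23 | (2R)-2,3-dihydroxy-1-[6-hydroxy-2,4-bis(methoxymethoxy)-3-(3-methylbut-2-en-1-yl)phenyl]-2-[2-methoxy-4-(methoxymethoxy)-3-(3-methylbut-2-en-1-yl)phenyl]propan-1-one | COc1c([C@@](O)(CO)C(=O)c2c(O)cc(OCOC)c(CC=C(C)C)c2OCOC)ccc(OCOC)c1CC=C(C)C | intermediate
24 | (3R)-3-hydroxy-3-[2-methoxy-4-(methoxymethoxy)-3-(3-methylbut-2-en-1-yl)phenyl]-5,7-bis(methoxymethoxy)-6-(3-methylbut-2-en-1-yl)-2,3-dihydro-4H-chromen-4-one | COc1c([C@@]2(O)COc3cc(OCOC)c(CC=C(C)C)c(OCOC)c3C2=O)ccc(OCOC)c1CC=C(C)C | intermediate
25 | (3R)-3,5,7-trihydroxy-3-[4-hydroxy-2-methoxy-3-(3-methylbut-2-en-1-yl)phenyl]-6-(3-methylbut-2-en-1-yl)-2,3-dihydro-4H-chromen-4-one | COc1c([C@@]2(O)COc3cc(O)c(CC=C(C)C)c(O)c3C2=O)ccc(O)c1CC=C(C)C | target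

## Step count and least certain steps

Total: 15 steps. Longest linear sequence: 11 steps (steps 1–4 and 9–15 from 1; the ring B branch, steps 5–8 and 9–15 from 8, is equally long).

**Step 12 (key step, beyond known chemistry).**
- Most likely failure: proton transfer within the water-derived ylide or enol outruns capture by formaldehyde, so that plain O–H insertion takes over. Water and the phosphoric acid both shuttle protons, and formaldehyde offers the catalyst no substituent to hold.
- Further risks: trapping of the carbene by the C5 acetal oxygen followed by a 1,2-shift, weak facial discrimination, and C–C bond formation at the ring A carbon of 21.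
- Fallback (known chemistry), leaving the route at deoxybenzoin 17 and rejoining at 24: Bu4NF/AcOH frees the O1 phenol to give 1-[6-hydroxy-2,4-bis(methoxymethoxy)-3-(3-methylbut-2-en-1-yl)phenyl]-2-[2-methoxy-4-(methoxymethoxy)-3-(3-methylbut-2-en-1-yl)phenyl]ethan-1-one F1. Paraformaldehyde and Et2NH in MeOH at reflux (α-methylenation, then oxa-Michael closure) give the racemic isoflavanone F2. Its potassium enolate (KHMDS, THF, −78 °C) is hydroxylated with an enantiopure (camphorsulfonyl)oxaziridine (Davis asymmetric enolate oxidation), using the antipode whose established facial preference for 2-substituted cyclic aryl ketone enolates corresponds to 3R. This gives 24 directly, so steps 11–14 are not needed.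

**Step 3.**
- Most likely failure: enolisation of dienone 5 before the Cope shift, which leaves the reverse-prenyl group at the ortho carbon, or thermal loss of the allyl unit. The formyl group and the acetals are also under thermal stress at 195 °C.
- Fallback, from 2 to 7 by directed metalation instead of sigmatropic shifts: 2 is silylated (TIPSCl, imidazole) to 2,4-bis(methoxymethoxy)-6-(triisopropylsilyloxy)benzaldehyde F3. The formyl group is masked in situ as its α-amino alkoxide with lithium N-methylpiperazide, and n-BuLi lithiates the only position flanked by two acetal oxygens. Coupling with 3 under CuBr·SMe2 catalysis and aqueous work-up releases the aldehyde and gives 7.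

**Step 9.**
- Most likely failure: Wurtz-type homocoupling while 15 forms, because the benzylic chloride is electron-rich and ionises easily. Silyl migration from the phenol oxygen to the new alkoxide is possible if the mixture warms.
- Fallback, from 12 to 17: MnO2 oxidises 12 to 2-methoxy-4-(methoxymethoxy)-3-(3-methylbut-2-en-1-yl)benzaldehyde F4, and TsNHNH2 converts it into the N-tosylhydrazone F5. Heating F5 with 7 and K2CO3 in dioxane generates the aryldiazomethane, which adds to the formyl group of 7 and, after a 1,2-hydride shift with loss of nitrogen, gives 17 (known tosylhydrazone–aldehyde coupling to ketones). Step 10 is then also skipped.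

**Step 14.**
- Most likely failure: slow displacement at the neopentyl-like C2, which lets the activated alcohol alkylate the hydrazine dicarboxylate or stall at the oxirane formed by the tertiary hydroxyl.
- Fallback, from 22 to 24: selective sulfonylation of the primary hydroxyl (TsCl, Et3N, Bu2SnO cat.) gives the (2R)-primary tosylate F6. Bu4NF then frees the O1 phenoxide, which displaces the tosylate directly or through the oxirane, in both cases without touching C3, to give 24.

**Step 15.**
- Most likely failure: acid-induced addition of the freed phenols to the prenyl double bonds (dimethylchroman formation), and to a lesser degree an acid-promoted α-ketol shift at C3–C4.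
- Fallback, from 24 to 25 without protic acid: Et3SiOTf and 2,2'-bipyridyl in CH2Cl2 at 0 °C exchange the three aryl methoxymethyl groups for triethylsilyl groups to give the tris(triethylsilyl) ether F7. HF·pyridine in THF at 0 °C then gives 25.

## Further compounds

F1 | step 12 | 1-[6-hydroxy-2,4-bis(methoxymethoxy)-3-(3-methylbut-2-en-1-yl)phenyl]-2-[2-methoxy-4-(methoxymethoxy)-3-(3-methylbut-2-en-1-yl)phenyl]ethan-1-one | COCOc1ccc(CC(=O)c2c(O)cc(OCOC)c(CC=C(C)C)c2OCOC)c(OC)c1CC=C(C)C
F2 | step 12 | rac-3-[2-methoxy-4-(methoxymethoxy)-3-(3-methylbut-2-en-1-yl)phenyl]-5,7-bis(methoxymethoxy)-6-(3-methylbut-2-en-1-yl)-2,3-dihydro-4H-chromen-4-one | COc1c(C2COc3cc(OCOC)c(CC=C(C)C)c(OCOC)c3C2=O)ccc(OCOC)c1CC=C(C)C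
F3 | step 3 | 2,4-bis(methoxymethoxy)-6-(triisopropylsilyloxy)benzaldehyde | O=Cc1c(O[Si](C(C)C)(C(C)C)C(C)C)cc(OCOC)cc1OCOC
F4 | step 9 | 2-methoxy-4-(methoxymethoxy)-3-(3-methylbut-2-en-1-yl)benzaldehyde | COCOc1ccc(C=O)c(OC)c1CC=C(C)C
F5 | step 9 | (E)-N'-[2-methoxy-4-(methoxymethoxy)-3-(3-methylbut-2-en-1-yl)benzylidene]-4-methylbenzenesulfonohydrazide | COCOc1ccc(/C=N/NS(=O)(=O)c2ccc(C)cc2)c(OC)c1CC=C(C)C
F6 | step 14 | (2R)-3-[2,4-bis(methoxymethoxy)-3-(3-methylbut-2-en-1-yl)-6-(triisopropylsilyloxy)phenyl]-2-hydroxy-2-[2-methoxy-4-(methoxymethoxy)-3-(3-methylbut-2-en-1-yl)phenyl]-3-oxopropyl 4-methylbenzenesulfonate | COc1c([C@@](O)(COS(=O)(=O)c2ccc(C)cc2)C(=O)c2c(O[Si](C(C)C)(C(C)C)C(C)C)cc(OCOC)c(CC=C(C)C)c2OCOC)ccc(OCOC)c1CC=C(C)C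
F7 | step 15 | (3R)-3-hydroxy-3-[2-methoxy-3-(3-methylbut-2-en-1-yl)-4-(triethylsilyloxy)phenyl]-6-(3-methylbut-2-en-1-yl)-5,7-bis(triethylsilyloxy)-2,3-dihydro-4H-chromen-4-one | COc1c([C@@]2(O)COc3cc(O[Si](CC)(CC)CC)c(CC=C(C)C)c(O[Si](CC)(CC)CC)c3C2=O)ccc(O[Si](CC)(CC)CC)c1CC=C(C)C
A1 | alternative 1 | 3-[2-methoxy-4-(methoxymethoxy)-3-(3-methylbut-2-en-1-yl)phenyl]-5,7-bis(methoxymethoxy)-6-(3-methylbut-2-en-1-yl)-4H-chromen-4-one | COc1c(-c2coc3cc(OCOC)c(CC=C(C)C)c(OCOC)c3c2=O)ccc(OCOC)c1CC=C(C)C
A2 | alternative 1 | cis-fused 2,3-epoxyisoflavanone, 5,7,4'-tris(methoxymethyl) ether, C3–O on the face required for 3R | COc1c([C@]23O[C@@H]3Oc4cc(OCOC)c(CC=C(C)C)c(OCOC)c4C2=O)ccc(OCOC)c1CC=C(C)C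
A3 | alternative 2 | methyl 2-[2,4-bis(tert-butyldimethylsilyloxy)-6-methoxy-3-(3-methylbut-2-en-1-yl)phenyl]-2-oxoacetate | COC(=O)C(=O)c1c(OC)cc(O[Si](C)(C)C(C)(C)C)c(CC=C(C)C)c1O[Si](C)(C)C(C)(C)C
A4 | alternative 2 | methyl 4,6-bis(tert-butyldimethylsilyloxy)-3-hydroxy-5-(3-methylbut-2-en-1-yl)-2,3-dihydro-1-benzofuran-3-carboxylate, configuration as in the SMILES | COC(=O)[C@@]1(O)COc2cc(O[Si](C)(C)C(C)(C)C)c(CC=C(C)C)c(O[Si](C)(C)C(C)(C)C)c21
A5 | alternative 2 | [4,6-bis(tert-butyldimethylsilyloxy)-3-hydroxy-5-(3-methylbut-2-en-1-yl)-2,3-dihydro-1-benzofuran-3-yl][4-(tert-butyldimethylsilyloxy)-2-methoxy-3-(3-methylbut-2-en-1-yl)phenyl]methanone, configuration as in the SMILES | COc1c(C(=O)[C@@]2(O)COc3cc(O[Si](C)(C)C(C)(C)C)c(CC=C(C)C)c(O[Si](C)(C)C(C)(C)C)c32)ccc(O[Si](C)(C)C(C)(C)C)c1CC=C(C)C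
A6 | alternative 3 | 2,4-bis(methoxymethoxy)-6-{2-[2-methoxy-4-(methoxymethoxy)-3-(3-methylbut-2-en-1-yl)phenyl]-2-oxoethoxy}-3-(3-methylbut-2-en-1-yl)benzaldehyde | O=Cc1c(OCC(=O)c2ccc(OCOC)c(CC=C(C)C)c2OC)cc(OCOC)c(CC=C(C)C)c1OCOC
A7 | alternative 3 | (3R)-3-hydroxy-3-[2-methoxy-4-(methoxymethoxy)-3-(3-methylbut-2-en-1-yl)phenyl]-5,7-bis(methoxymethoxy)-6-(3-methylbut-2-en-1-yl)-2,3-dihydro-4H-chromen-4-one | COc1c([C@@]2(O)COc3cc(OCOC)c(CC=C(C)C)c(OCOC)c3C2=O)ccc(OCOC)c1CC=C(C)C
A8 | alternative 3 | 2-bromo-1-[2-methoxy-4-(methoxymethoxy)-3-(3-methylbut-2-en-1-yl)phenyl]ethan-1-one | COCOc1ccc(C(=O)CBr)c(OC)c1CC=C(C)C
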